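**Plan**

- Cuts: the CH2–CH2 bond of the linker (made as an olefin by Wittig, then diimide). In the decalin (naphthalene locants, C1 = CMe2), after trading the C2 arm for a ketone and placing a sulfonyl group on C8, the ring bonds C4a–C8a and C7–C8. In the dioxane, the O–C3 and O–C6 bonds.
- Enabling feature: ring A is a cyclohexene (C5=C6) whose allylic carbon C4a and its neighbour C8a are the two fusion atoms, so a retro-[4+2] across C4a–C8a/C7–C8 opens rings A and B together to an acyclic 1,3,9-decatriene in which C4–C3–C2–C1 is the four-atom tether.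
- Forward: auxiliary alkylation, enyne coupling and semireduction to a (Z)-diene, nitrile aldol and HWE give the trienone. One intramolecular Diels–Alder closes ring A and ring B together. Desulfonylation and ketone → enol triflate → ester → CH2PPh3+ follow.
- The 6-formyl-1,2-dioxane is built separately from geranyl acetate. Wittig union, diimide reduction and oxidation of the masked carboxyl complete the chain.
- Stereochemistry: the auxiliary-set C3 methyl (erased later) selects the diene face through a chair tether, and the (Z)-diene geometry enforces the cis fusion (4aR,8aS). In the dioxane, Cα and C3 come from an Evans syn-aldol followed by SN2 inversion at C3, and C6 from a Sharpless epoxide opened with inversion by H2O2.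

Key step: step 10

Remark: decalin atoms carry naphthalene locants with C1 = CMe2 throughout; both 4-benzyl-3-propionyloxazolidinones, propargyl bromide, 2-bromopropene, isobutyronitrile, diethyl [(phenylsulfonyl)methyl]phosphonate and geranyl acetate are taken to be commercial.

**Route**

Step 1
Reactants: 1 (S)-4-benzyl-3-propionyl-1,3-oxazolidin-2-one; 2 propargyl bromide
Product: 4 (S)-4-benzyl-3-[(R)-2-methylpent-4-ynoyl]-1,3-oxazolidin-2-one, via sodium Z-enolate 3 (not isolated)
Conditions: NaHMDS, THF, −78 °C; then 2, −78 → −40 °C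
Reagents that add atoms: none
Why: Evans asymmetric alkylation, in which the chelated sodium Z-enolate is attacked by the reactive propargylic bromide on the face opposite the benzyl group, setting the R methyl centre that becomes C3.

Step 2
Reactants: 4 (S)-4-benzyl-3-[(R)-2-methylpent-4-ynoyl]-1,3-oxazolidin-2-one; 5 2-bromopropene
Product: 6 (S)-4-benzyl-3-[(R)-2,6-dimethylhept-6-en-4-ynoyl]-1,3-oxazolidin-2-one
Conditions: PdCl2(PPh3)2 (3 mol%), CuI (5 mol%), Et3N, THF, rt
Reagents that add atoms: none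
Why: Sonogashira coupling of the terminal alkyne with a vinyl bromide under mild amine base installs the isopropenyl group as a conjugated enyne without touching the imide or its α-centre.

Step 3
Reactants: 6 (S)-4-benzyl-3-[(R)-2,6-dimethylhept-6-en-4-ynoyl]-1,3-oxazolidin-2-one
Product: 7 (R)-2,6-dimethylhept-6-en-4-yn-1-ol
Conditions: LiBH4, MeOH (1 equiv), Et2O, 0 °C
Reagents that add atoms: none
Why: Reductive removal of the Evans auxiliary, since borohydride attacks only the exocyclic imide carbonyl and gives the primary alcohol without epimerisation while the enyne is inert.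

Step 4
Reactants: 7 (R)-2,6-dimethylhept-6-en-4-yn-1-ol
Product: 8 (2R,4Z)-2,6-dimethylhepta-4,6-dien-1-ol
Conditions: Zn(Cu/Ag), MeOH/H2O (1:1), 40 °C
Reagents that add atoms: none
Why: Boland-type semireduction with activated zinc reduces only the conjugated triple bond by syn hydrogen delivery, so the (Z)-diene should form without over-reduction.

Step 5
Reactants: 8 (2R,4Z)-2,6-dimethylhepta-4,6-dien-1-ol
Product: 9 (2R,4Z)-2,6-dimethylhepta-4,6-dienal
Conditions: Dess–Martin periodinane, NaHCO3, CH2Cl2, 0 °C → rt; used crude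
Reagents that add atoms: none
Why: Dess–Martin oxidation under buffered non-basic conditions should give the α-branched aldehyde without epimerisation or isomerisation of the (Z)-diene.

Step 6
Reactants: 9 (2R,4Z)-2,6-dimethylhepta-4,6-dienal; 10 isobutyronitrile
Product: 12 (4R,6Z)-3-hydroxy-2,2,4,8-tetramethylnona-6,8-dienenitrile (mixture at C3), via 2-lithio-2-methylpropanenitrile 11 (not isolated)
Conditions: LDA, THF, −78 °C (10 → 11); then 9, −78 °C; aq. NH4Cl
Reagents that add atoms: none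
Why: Aldol-type addition of a lithiated nitrile to the aldehyde forms the C1–C2 bond and the gem-dimethyl quaternary carbon in one operation, the new carbinol centre being unimportant because it is oxidised in step 9.

Step 7
Reactants: 12 (4R,6Z)-3-hydroxy-2,2,4,8-tetramethylnona-6,8-dienenitrile
Product: 14 (4R,6Z)-3-hydroxy-2,2,4,8-tetramethylnona-6,8-dienal (mixture at C3), via N-aluminio aldimine 13 (not isolated)
Conditions: DIBAL-H (3 equiv), PhMe, −78 → 0 °C; then aq. Rochelle salt, wet SiO2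
Reagents that add atoms: water, O
Why: DIBAL-H half-reduction of a nitrile stops at the metallated aldimine, which is hydrolysed to the aldehyde on work-up, and the β-hydroxy aldehyde cannot dehydrate because its α-carbon is quaternary.

Step 8
Reactants: 14 (4R,6Z)-3-hydroxy-2,2,4,8-tetramethylnona-6,8-dienal; 15 diethyl [(phenylsulfonyl)methyl]phosphonate
Product: 17 (3Z,6R,9E)-2,6,8,8-tetramethyl-10-(phenylsulfonyl)deca-1,3,9-trien-7-ol (mixture at C7), via sodium phosphonate carbanion 16 (not isolated)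
Conditions: NaH (1.0 equiv to 15), THF, 0 °C (15 → 16); then 14, 0 °C → rt
Reagents that add atoms: none
Why: Horner–Wadsworth–Emmons olefination with a sulfonyl-stabilised phosphonate gives the (E)-vinyl sulfone selectively, and the stabilised anion is too weak a base to trigger retro-aldol of the free alcohol.

Step 9
Reactants: 17 (3Z,6R,9E)-2,6,8,8-tetramethyl-10-(phenylsulfonyl)deca-1,3,9-trien-7-ol
Product: 18 (3Z,6R,9E)-2,6,8,8-tetramethyl-10-(phenylsulfonyl)deca-1,3,9-trien-7-one
Conditions: Dess–Martin periodinane, NaHCO3, CH2Cl2, rt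
Reagents that add atoms: none
Why: Dess–Martin oxidation converts the hindered secondary alcohol to the ketone under neutral conditions that leave the α-methyl centre, the (Z)-diene and the vinyl sulfone untouched.

Step 10
Reactants: 18 (3Z,6R,9E)-2,6,8,8-tetramethyl-10-(phenylsulfonyl)deca-1,3,9-trien-7-one
Product: 19 cis-fused (3R,4aR,8R,8aS)-1,1,3,6-tetramethyl-8-(phenylsulfonyl)-3,4,4a,7,8,8a-hexahydronaphthalen-2(1H)-one
Conditions: PhMe (0.01 M), BHT (cat.), 150 °C, sealed tube
Reagents that add atoms: none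
Why: A thermal, concerted but asynchronous [4+2] (type-1 intramolecular Diels–Alder of a 1,3,9-decatriene; closest known classes are sulfonyl-activated decatriene cyclisations and the cis-specific cyclisations of (Z)-dienes) forms C4a–C8a and C7–C8 in one event. Ring A closes as the cyclohexene of the cycloaddition itself and ring B as the fused six-membered ring completed by the C4a–C8a bond, with the C4–C1 tether in a chair. Because the tether leaves the diene from its Z (inside) position, only the tether-exo transition state is within reach, so C4a and C8a are set cis and the quaternary C1 stays clear of the diene underside, which a cis mode from an (E)-diene could not avoid; the E-sulfonyl group then lies endo and sets the temporary C8 centre as drawn. The diene face is chosen by the C3 methyl, which sits equatorial in the chair because the other face would put it 1,3-diaxial to a C1 methyl, and this relays 3R to 4aR,8aS. The step needs cycloaddition to outrun the [1,5]-hydrogen shift open to a (Z)-diene; the gem-dimethyl/keto tether (reactive-rotamer effect), the sulfonyl activation and a temperature held near 150 °C, where that shift is expected to be slow, are what should secure it.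

Step 11
Reactants: 19 (3R,4aR,8R,8aS)-1,1,3,6-tetramethyl-8-(phenylsulfonyl)-3,4,4a,7,8,8a-hexahydronaphthalen-2(1H)-one
Product: 20 (3R,4aR,8aS)-1,1,3,6-tetramethyl-3,4,4a,7,8,8a-hexahydronaphthalen-2(1H)-one
Conditions: 6% Na/Hg, Na2HPO4, MeOH/THF, −20 °C
Reagents that add atoms: none
Why: Reductive desulfonylation by electron transfer from sodium amalgam cleaves the C8–S bond, the aryl sulfone being reduced more readily than the doubly α-branched dialkyl ketone, and neither fusion centre is adjacent to an acidifying group.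

Step 12
Reactants: 20 (3R,4aR,8aS)-1,1,3,6-tetramethyl-3,4,4a,7,8,8a-hexahydronaphthalen-2(1H)-one
Product: 22 (4aR,8aS)-1,1,3,6-tetramethyl-1,4,4a,7,8,8a-hexahydronaphthalen-2-yl trifluoromethanesulfonate, via potassium enolate 21 (not isolated)
Conditions: KHMDS, THF, −78 °C; Comins' reagent, −78 → 0 °C
Reagents that add atoms: N-(5-chloropyridin-2-yl)-1,1,1-trifluoro-N-[(trifluoromethyl)sulfonyl]methanesulfonamide (Comins' reagent), O=S(=O)(N(c1ccc(Cl)cn1)S(=O)(=O)C(F)(F)F)C(F)(F)F
Why: Enolisation is regiospecific because only C3 carries an α-hydrogen, and O-sulfonylation of the enolate gives the tetrasubstituted enol triflate while erasing the C3 centre that has served its purpose.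

Step 13
Reactants: 22 (4aR,8aS)-1,1,3,6-tetramethyl-1,4,4a,7,8,8a-hexahydronaphthalen-2-yl trifluoromethanesulfonate
Product: 23 methyl (4aR,8aS)-1,1,3,6-tetramethyl-1,4,4a,7,8,8a-hexahydronaphthalene-2-carboxylate
Conditions: Pd(OAc)2 (10 mol%), dppf, Et3N, CO (1 atm), MeOH/DMF, 70 °C
Reagents that add atoms: carbon monoxide, [C-]#[O+]; methanol, CO
Why: Palladium-catalysed alkoxycarbonylation of an enol triflate (oxidative addition, CO insertion, methanolysis) introduces the one-carbon unit at C2 with the double bond fixed at C2=C3.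

Step 14
Reactants: 23 methyl (4aR,8aS)-1,1,3,6-tetramethyl-1,4,4a,7,8,8a-hexahydronaphthalene-2-carboxylate
Product: 24 [(4aR,8aS)-1,1,3,6-tetramethyl-1,4,4a,7,8,8a-hexahydronaphthalen-2-yl]methanol
Conditions: DIBAL-H, CH2Cl2, −78 → 0 °C
Reagents that add atoms: none
Why: DIBAL-H 1,2-reduction of the unsaturated ester gives the allylic alcohol without touching either ring alkene.

Step 15
Reactants: 24 [(4aR,8aS)-1,1,3,6-tetramethyl-1,4,4a,7,8,8a-hexahydronaphthalen-2-yl]methanol
Product: 25 {[(4aR,8aS)-1,1,3,6-tetramethyl-1,4,4a,7,8,8a-hexahydronaphthalen-2-yl]methyl}triphenylphosphonium bromide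
Conditions: Ph3P·HBr, MeOH/CH2Cl2, rt
Reagents that add atoms: triphenylphosphine hydrobromide, [Br-].c1ccc(cc1)[PH+](c1ccccc1)c1ccccc1
Why: Allylic alcohols of the β-cyclogeraniol type are converted directly into phosphonium salts by triphenylphosphine hydrobromide through the stabilised allyl cation, which is captured at its primary terminus.

Step 16
Reactants: 26 geranyl acetate
Product: 28 (2E)-3-methyl-6-oxohex-2-en-1-yl acetate, via secondary ozonide 27 (not isolated)
Conditions: O3 (1.0 equiv, Sudan Red 7B end point), CH2Cl2, −78 °C; Me2S, −78 °C → rt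
Reagents that add atoms: ozone, [O-][O+]=O
Why: Ozonolysis with one equivalent of ozone cleaves the electron-rich isopropylidene double bond in preference to the one deactivated by the allylic acetate, and reductive work-up gives the aldehyde.

Step 17
Reactants: 28 (2E)-3-methyl-6-oxohex-2-en-1-yl acetate; 29 (R)-4-benzyl-3-propionyl-1,3-oxazolidin-2-one
Product: 31 (R)-4-benzyl-3-[(2R,3S,6E)-8-acetoxy-3-hydroxy-2,6-dimethyloct-6-enoyl]-1,3-oxazolidin-2-one, via dibutylboron Z-enolate 30 (not isolated)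
Conditions: Bu2BOTf, iPr2NEt, CH2Cl2, 0 °C (29 → 30); 28, −78 → 0 °C; pH 7 buffer, MeOH, 30% H2O2, 0 °C
Reagents that add atoms: none
Why: Evans syn-aldol reaction, in which the boron Z-enolate reacts through a Zimmerman–Traxler chair with the auxiliary dipole opposed, setting the 2R methyl and 3S hydroxyl centres.

Step 18
Reactants: 31 (R)-4-benzyl-3-[(2R,3S,6E)-8-acetoxy-3-hydroxy-2,6-dimethyloct-6-enoyl]-1,3-oxazolidin-2-one
Product: 32 (2E,6S,7S)-6,8-dihydroxy-3,7-dimethyloct-2-en-1-yl acetate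
Conditions: NaBH4, THF/H2O (4:1), 0 °C → rt
Reagents that add atoms: none
Why: Borohydride cleavage of the activated N-acyloxazolidinone in wet THF reduces the imide to the primary alcohol and should leave the unactivated alkyl acetate in place.

Step 19
Reactants: 32 (2E,6S,7S)-6,8-dihydroxy-3,7-dimethyloct-2-en-1-yl acetate
Product: 33 (2E,6S,7S)-8-[(tert-butyldiphenylsilyl)oxy]-6-hydroxy-3,7-dimethyloct-2-en-1-yl acetate
Conditions: TBDPSCl, imidazole, CH2Cl2, 0 °C
Reagents that add atoms: tert-butyl(chloro)diphenylsilane, CC(C)(C)[Si](Cl)(c1ccccc1)c1ccccc1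
Why: Silylation with the bulky TBDPS chloride is selective for the primary hydroxyl over the hindered secondary one.

Step 20
Reactants: 33 (2E,6S,7S)-8-[(tert-butyldiphenylsilyl)oxy]-6-hydroxy-3,7-dimethyloct-2-en-1-yl acetate
Product: 34 (2E,6S,7S)-8-[(tert-butyldiphenylsilyl)oxy]-3,7-dimethyl-6-[(methylsulfonyl)oxy]oct-2-en-1-yl acetate
Conditions: MsCl, Et3N, CH2Cl2, 0 °C
Reagents that add atoms: methanesulfonyl chloride, CS(=O)(=O)Cl
Why: Mesylation turns the remaining secondary hydroxyl into a leaving group with retention, ready for the later SN2 ring closure.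

Step 21
Reactants: 34 (2E,6S,7S)-8-[(tert-butyldiphenylsilyl)oxy]-3,7-dimethyl-6-[(methylsulfonyl)oxy]oct-2-en-1-yl acetate
Product: 35 (2S,3S,6E)-1-[(tert-butyldiphenylsilyl)oxy]-8-hydroxy-2,6-dimethyloct-6-en-3-yl methanesulfonate
Conditions: K2CO3 (0.2 equiv), MeOH, 0 °C
Reagents that add atoms: none
Why: Base-catalysed transesterification with methanol removes the acetate to free the allylic alcohol, the secondary mesylate and the silyl ether being stable to these conditions.

Step 22
Reactants: 35 (2S,3S,6E)-1-[(tert-butyldiphenylsilyl)oxy]-8-hydroxy-2,6-dimethyloct-6-en-3-yl methanesulfonate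
Product: 36 (2S,3S)-1-[(tert-butyldiphenylsilyl)oxy]-5-[(2R,3R)-3-(hydroxymethyl)-2-methyloxiran-2-yl]-2-methylpentan-3-yl methanesulfonate
Conditions: Ti(OiPr)4 (10 mol%), D-(−)-DET (12 mol%), TBHP, 4 Å MS, CH2Cl2, −20 °C
Reagents that add atoms: tert-butyl hydroperoxide, CC(C)(C)OO
Why: Sharpless asymmetric epoxidation of the (E)-trisubstituted allylic alcohol with D-(−)-diethyl tartrate delivers oxygen to the face that gives the (2R,3R)-epoxide, setting the tertiary C–O centre under reagent control.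

Step 23
Reactants: 36 (2S,3S)-1-[(tert-butyldiphenylsilyl)oxy]-5-[(2R,3R)-3-(hydroxymethyl)-2-methyloxiran-2-yl]-2-methylpentan-3-yl methanesulfonate
Product: 37 (2S,3S,6S,7R)-1-[(tert-butyldiphenylsilyl)oxy]-6-hydroperoxy-7,8-dihydroxy-2,6-dimethyloctan-3-yl methanesulfonate
Conditions: anhydrous ethereal H2O2 (excess), phosphomolybdic acid (cat.), Et2O, rt
Reagents that add atoms: hydrogen peroxide, OO
Why: Molybdenum-catalysed perhydrolysis of an epoxide, in which hydrogen peroxide opens the activated trisubstituted epoxide at its tertiary carbon with inversion to give the 6S tertiary hydroperoxide while the carbinol centre is untouched.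

Step 24
Reactants: 37 (2S,3S,6S,7R)-1-[(tert-butyldiphenylsilyl)oxy]-6-hydroperoxy-7,8-dihydroxy-2,6-dimethyloctan-3-yl methanesulfonate
Product: 38 (1R)-1-[(3S,6R)-6-{(2S)-1-[(tert-butyldiphenylsilyl)oxy]propan-2-yl}-3-methyl-1,2-dioxan-3-yl]ethane-1,2-diol
Conditions: KOtBu (1.05 equiv), 18-crown-6, PhMe, 0 °C
Reagents that add atoms: none
Why: Intramolecular alkylation of a hydroperoxide, the selectively formed peroxide anion displacing the secondary mesylate in a 6-exo-tet SN2 reaction with inversion, which closes the 1,2-dioxane and places the ring C–O bond anti to the α-methyl group.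

Step 25
Reactants: 38 (1R)-1-[(3S,6R)-6-{(2S)-1-[(tert-butyldiphenylsilyl)oxy]propan-2-yl}-3-methyl-1,2-dioxan-3-yl]ethane-1,2-diol
Product: 39 (3S,6R)-6-{(2S)-1-[(tert-butyldiphenylsilyl)oxy]propan-2-yl}-3-methyl-1,2-dioxane-3-carbaldehyde
Conditions: NaIO4, THF/pH 7 buffer, 0 °C; used at once
Reagents that add atoms: none
Why: Malaprade glycol cleavage with periodate excises the terminal carbon and unveils the α-peroxy aldehyde under neutral conditions that a dialkyl peroxide tolerates.

Step 26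
Reactants: 25 {[(4aR,8aS)-1,1,3,6-tetramethyl-1,4,4a,7,8,8a-hexahydronaphthalen-2-yl]methyl}triphenylphosphonium bromide; 39 (3S,6R)-6-{(2S)-1-[(tert-butyldiphenylsilyl)oxy]propan-2-yl}-3-methyl-1,2-dioxane-3-carbaldehyde
Product: 41 tert-butyl{(2S)-2-[(3R,6S)-6-methyl-6-{2-[(4aR,8aS)-1,1,3,6-tetramethyl-1,4,4a,7,8,8a-hexahydronaphthalen-2-yl]ethenyl}-1,2-dioxan-3-yl]propoxy}diphenylsilane (E/Z mixture), via phosphorus ylide 40 (not isolated)
Conditions: KHMDS (0.95 equiv to 25), THF, −78 → 0 °C (25 → 40); then 39, −78 → 0 °C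
Reagents that add atoms: none
Why: Wittig olefination of the allylic ylide under salt-free conditions proceeds through the oxaphosphetane with an aldehyde that has no α-hydrogen, and the alkene geometry is immaterial because this bond is reduced next.

Step 27
Reactants: 41 tert-butyl{(2S)-2-[(3R,6S)-6-methyl-6-{2-[(4aR,8aS)-1,1,3,6-tetramethyl-1,4,4a,7,8,8a-hexahydronaphthalen-2-yl]ethenyl}-1,2-dioxan-3-yl]propoxy}diphenylsilane
Product: 42 tert-butyl{(2S)-2-[(3R,6R)-6-methyl-6-{2-[(4aR,8aS)-1,1,3,6-tetramethyl-1,4,4a,7,8,8a-hexahydronaphthalen-2-yl]ethyl}-1,2-dioxan-3-yl]propoxy}diphenylsilane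
Conditions: 2-nitrobenzenesulfonyl hydrazide (excess, in portions), Et3N, CH2Cl2, rt
Reagents that add atoms: none
Why: Diimide reduction is a concerted syn hydrogen transfer that does not cleave O–O bonds and discriminates strongly by substitution, so only the 1,2-disubstituted alkene should be saturated while the tri- and tetrasubstituted ring alkenes remain.

Step 28
Reactants: 42 tert-butyl{(2S)-2-[(3R,6R)-6-methyl-6-{2-[(4aR,8aS)-1,1,3,6-tetramethyl-1,4,4a,7,8,8a-hexahydronaphthalen-2-yl]ethyl}-1,2-dioxan-3-yl]propoxy}diphenylsilane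
Product: 43 (2S)-2-[(3R,6R)-6-methyl-6-{2-[(4aR,8aS)-1,1,3,6-tetramethyl-1,4,4a,7,8,8a-hexahydronaphthalen-2-yl]ethyl}-1,2-dioxan-3-yl]propan-1-ol
Conditions: TBAF, AcOH (1:1), THF, rt
Reagents that add atoms: none
Why: Fluoride-mediated desilylation, buffered with acetic acid so that no base strong enough to fragment the peroxide is present, frees the primary alcohol.

Step 29
Reactants: 43 (2S)-2-[(3R,6R)-6-methyl-6-{2-[(4aR,8aS)-1,1,3,6-tetramethyl-1,4,4a,7,8,8a-hexahydronaphthalen-2-yl]ethyl}-1,2-dioxan-3-yl]propan-1-ol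
Product: 45 (2R)-2-[(3R,6R)-6-methyl-6-{2-[(4aR,8aS)-1,1,3,6-tetramethyl-1,4,4a,7,8,8a-hexahydronaphthalen-2-yl]ethyl}-1,2-dioxan-3-yl]propanoic acid (CNP0122760.1), via peroxy aldehyde 44 (not isolated)
Conditions: TEMPO (0.2 equiv), PhI(OAc)2 (2.2 equiv), MeCN/pH 7 buffer (1:1), rt
Reagents that add atoms: water, O
Why: Oxoammonium (TEMPO/PhI(OAc)2) oxidation in aqueous acetonitrile takes the primary alcohol through the aldehyde hydrate to the acid under near-neutral conditions that should spare the peroxide, both alkenes and the α-stereocentre.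

**Compound list**

1 | (S)-4-benzyl-3-propionyl-1,3-oxazolidin-2-one | CCC(=O)N1[C@@H](Cc2ccccc2)COC1=O | starting material
2 | propargyl bromide | C#CCBr | starting material
3 | sodium (Z)-enolate of 1 | C/C=C(\[O-])N1[C@@H](Cc2ccccc2)COC1=O.[Na+] | intermediate
4 | (S)-4-benzyl-3-[(R)-2-methylpent-4-ynoyl]-1,3-oxazolidin-2-one | C#CC[C@@H](C)C(=O)N1[C@@H](Cc2ccccc2)COC1=O | intermediate
5 | 2-bromopropene | C=C(C)Br | starting material
6 | (S)-4-benzyl-3-[(R)-2,6-dimethylhept-6-en-4-ynoyl]-1,3-oxazolidin-2-one | C=C(C)C#CC[C@@H](C)C(=O)N1[C@@H](Cc2ccccc2)COC1=O | intermediate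
7 | (R)-2,6-dimethylhept-6-en-4-yn-1-ol | C=C(C)C#CC[C@@H](C)CO | intermediate
8 | (2R,4Z)-2,6-dimethylhepta-4,6-dien-1-ol | C=C(C)/C=C\C[C@@H](C)CO | intermediate
9 | (2R,4Z)-2,6-dimethylhepta-4,6-dienal | C=C(C)/C=C\C[C@@H](C)C=O | intermediate
10 | isobutyronitrile | CC(C)C#N | starting material
11 | 2-lithio-2-methylpropanenitrile | [Li]C(C)(C)C#N | intermediate
12 | (4R,6Z)-3-hydroxy-2,2,4,8-tetramethylnona-6,8-dienenitrile (mixture at C3) | C=C(C)/C=C\C[C@@H](C)C(O)C(C)(C)C#N | intermediate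
13 | (4R,6Z)-3-hydroxy-2,2,4,8-tetramethylnona-6,8-dien-1-imine, present as its N-aluminium derivative and drawn as the free imine | C=C(C)/C=C\C[C@@H](C)C(O)C(C)(C)C=N | intermediate
14 | (4R,6Z)-3-hydroxy-2,2,4,8-tetramethylnona-6,8-dienal (mixture at C3) | C=C(C)/C=C\C[C@@H](C)C(O)C(C)(C)C=O | intermediate
15 | diethyl [(phenylsulfonyl)methyl]phosphonate | CCOP(=O)(OCC)CS(=O)(=O)c1ccccc1 | starting material
16 | sodium (diethoxyphosphoryl)(phenylsulfonyl)methanide | CCOP(=O)(OCC)[CH-]S(=O)(=O)c1ccccc1.[Na+] | intermediate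
17 | (3Z,6R,9E)-2,6,8,8-tetramethyl-10-(phenylsulfonyl)deca-1,3,9-trien-7-ol (mixture at C7) | C=C(C)/C=C\C[C@@H](C)C(O)C(C)(C)/C=C/S(=O)(=O)c1ccccc1 | intermediate
18 | (3Z,6R,9E)-2,6,8,8-tetramethyl-10-(phenylsulfonyl)deca-1,3,9-trien-7-one | C=C(C)/C=C\C[C@@H](C)C(=O)C(C)(C)/C=C/S(=O)(=O)c1ccccc1 | intermediate
19 | cis-fused (3R,4aR,8R,8aS)-1,1,3,6-tetramethyl-8-(phenylsulfonyl)-3,4,4a,7,8,8a-hexahydronaphthalen-2(1H)-one | CC1=C[C@H]2C[C@@H](C)C(=O)C(C)(C)[C@H]2[C@H](S(=O)(=O)c2ccccc2)C1 | intermediate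
20 | (3R,4aR,8aS)-1,1,3,6-tetramethyl-3,4,4a,7,8,8a-hexahydronaphthalen-2(1H)-one (C3 is erased in step 12) | CC1=C[C@H]2C[C@@H](C)C(=O)C(C)(C)[C@H]2CC1 | intermediate
21 | potassium enolate of 20 | CC1=C[C@H]2CC(C)=C([O-])C(C)(C)[C@H]2CC1.[K+] | intermediate
22 | (4aR,8aS)-1,1,3,6-tetramethyl-1,4,4a,7,8,8a-hexahydronaphthalen-2-yl trifluoromethanesulfonate | CC1=C[C@H]2CC(C)=C(OS(=O)(=O)C(F)(F)F)C(C)(C)[C@H]2CC1 | intermediate
23 | methyl (4aR,8aS)-1,1,3,6-tetramethyl-1,4,4a,7,8,8a-hexahydronaphthalene-2-carboxylate | CC1=C[C@H]2CC(C)=C(C(=O)OC)C(C)(C)[C@H]2CC1 | intermediate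
24 | [(4aR,8aS)-1,1,3,6-tetramethyl-1,4,4a,7,8,8a-hexahydronaphthalen-2-yl]methanol | CC1=C[C@H]2CC(C)=C(CO)C(C)(C)[C@H]2CC1 | intermediate
25 | {[(4aR,8aS)-1,1,3,6-tetramethyl-1,4,4a,7,8,8a-hexahydronaphthalen-2-yl]methyl}triphenylphosphonium bromide | CC1=C[C@H]2CC(C)=C(C[P+](c3ccccc3)(c3ccccc3)c3ccccc3)C(C)(C)[C@H]2CC1.[Br-] | intermediate
26 | geranyl acetate | CC(=O)OC/C=C(\C)CCC=C(C)C | starting material
27 | secondary ozonide of the 6,7-double bond of 26 | CC(=O)OC/C=C(\C)CCC1OOC(C)(C)O1 | intermediate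
28 | (2E)-3-methyl-6-oxohex-2-en-1-yl acetate | CC(=O)OC/C=C(\C)CCC=O | intermediate
29 | (R)-4-benzyl-3-propionyl-1,3-oxazolidin-2-one | CCC(=O)N1[C@H](Cc2ccccc2)COC1=O | starting material
30 | dibutylboron (Z)-enolate of 29 | C/C=C(\OB(CCCC)CCCC)N1[C@H](Cc2ccccc2)COC1=O | intermediate
31 | (R)-4-benzyl-3-[(2R,3S,6E)-8-acetoxy-3-hydroxy-2,6-dimethyloct-6-enoyl]-1,3-oxazolidin-2-one | CC(=O)OC/C=C(\C)CC[C@H](O)[C@@H](C)C(=O)N1[C@H](Cc2ccccc2)COC1=O | intermediate
32 | (2E,6S,7S)-6,8-dihydroxy-3,7-dimethyloct-2-en-1-yl acetate | CC(=O)OC/C=C(\C)CC[C@H](O)[C@@H](C)CO | intermediate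
33 | (2E,6S,7S)-8-[(tert-butyldiphenylsilyl)oxy]-6-hydroxy-3,7-dimethyloct-2-en-1-yl acetate | CC(=O)OC/C=C(\C)CC[C@H](O)[C@@H](C)CO[Si](c1ccccc1)(c1ccccc1)C(C)(C)C | intermediate
34 | (2E,6S,7S)-8-[(tert-butyldiphenylsilyl)oxy]-3,7-dimethyl-6-[(methylsulfonyl)oxy]oct-2-en-1-yl acetate | CC(=O)OC/C=C(\C)CC[C@H](OS(C)(=O)=O)[C@@H](C)CO[Si](c1ccccc1)(c1ccccc1)C(C)(C)C | intermediate
35 | (2S,3S,6E)-1-[(tert-butyldiphenylsilyl)oxy]-8-hydroxy-2,6-dimethyloct-6-en-3-yl methanesulfonate | OC/C=C(\C)CC[C@H](OS(C)(=O)=O)[C@@H](C)CO[Si](c1ccccc1)(c1ccccc1)C(C)(C)C | intermediate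
36 | (2S,3S)-1-[(tert-butyldiphenylsilyl)oxy]-5-[(2R,3R)-3-(hydroxymethyl)-2-methyloxiran-2-yl]-2-methylpentan-3-yl methanesulfonate | OC[C@H]1O[C@]1(C)CC[C@H](OS(C)(=O)=O)[C@@H](C)CO[Si](c2ccccc2)(c2ccccc2)C(C)(C)C | intermediate
37 | (2S,3S,6S,7R)-1-[(tert-butyldiphenylsilyl)oxy]-6-hydroperoxy-7,8-dihydroxy-2,6-dimethyloctan-3-yl methanesulfonate | OC[C@@H](O)[C@@](C)(OO)CC[C@H](OS(C)(=O)=O)[C@@H](C)CO[Si](c1ccccc1)(c1ccccc1)C(C)(C)C | intermediate
38 | (1R)-1-[(3S,6R)-6-{(2S)-1-[(tert-butyldiphenylsilyl)oxy]propan-2-yl}-3-methyl-1,2-dioxan-3-yl]ethane-1,2-diol | OC[C@@H](O)[C@]1(C)CC[C@H]([C@@H](C)CO[Si](c2ccccc2)(c2ccccc2)C(C)(C)C)OO1 | intermediate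
39 | (3S,6R)-6-{(2S)-1-[(tert-butyldiphenylsilyl)oxy]propan-2-yl}-3-methyl-1,2-dioxane-3-carbaldehyde | O=C[C@]1(C)CC[C@H]([C@@H](C)CO[Si](c2ccccc2)(c2ccccc2)C(C)(C)C)OO1 | intermediate
40 | {[(4aR,8aS)-1,1,3,6-tetramethyl-1,4,4a,7,8,8a-hexahydronaphthalen-2-yl]methylidene}triphenylphosphorane | CC1=C[C@H]2CC(C)=C(C=P(c3ccccc3)(c3ccccc3)c3ccccc3)C(C)(C)[C@H]2CC1 | intermediate
41 | tert-butyl{(2S)-2-[(3R,6S)-6-methyl-6-{2-[(4aR,8aS)-1,1,3,6-tetramethyl-1,4,4a,7,8,8a-hexahydronaphthalen-2-yl]ethenyl}-1,2-dioxan-3-yl]propoxy}diphenylsilane (E/Z mixture) | CC1=C[C@H]2CC(C)=C(C=C[C@]3(C)CC[C@H]([C@@H](C)CO[Si](c4ccccc4)(c4ccccc4)C(C)(C)C)OO3)C(C)(C)[C@H]2CC1 | intermediate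
42 | tert-butyl{(2S)-2-[(3R,6R)-6-methyl-6-{2-[(4aR,8aS)-1,1,3,6-tetramethyl-1,4,4a,7,8,8a-hexahydronaphthalen-2-yl]ethyl}-1,2-dioxan-3-yl]propoxy}diphenylsilane | CC1=C[C@H]2CC(C)=C(CC[C@]3(C)CC[C@H]([C@@H](C)CO[Si](c4ccccc4)(c4ccccc4)C(C)(C)C)OO3)C(C)(C)[C@H]2CC1 | intermediate
43 | (2S)-2-[(3R,6R)-6-methyl-6-{2-[(4aR,8aS)-1,1,3,6-tetramethyl-1,4,4a,7,8,8a-hexahydronaphthalen-2-yl]ethyl}-1,2-dioxan-3-yl]propan-1-ol | CC1=C[C@H]2CC(C)=C(CC[C@]3(C)CC[C@H]([C@@H](C)CO)OO3)C(C)(C)[C@H]2CC1 | intermediate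
44 | (2R)-2-[(3R,6R)-6-methyl-6-{2-[(4aR,8aS)-1,1,3,6-tetramethyl-1,4,4a,7,8,8a-hexahydronaphthalen-2-yl]ethyl}-1,2-dioxan-3-yl]propanal | CC1=C[C@H]2CC(C)=C(CC[C@]3(C)CC[C@H]([C@@H](C)C=O)OO3)C(C)(C)[C@H]2CC1 | intermediate
45 | (2R)-2-[(3R,6R)-6-methyl-6-{2-[(4aR,8aS)-1,1,3,6-tetramethyl-1,4,4a,7,8,8a-hexahydronaphthalen-2-yl]ethyl}-1,2-dioxan-3-yl]propanoic acid (CNP0122760.1) | CC1=C[C@H]2CC(C)=C(CC[C@]3(C)CC[C@H]([C@@H](C)C(=O)O)OO3)C(C)(C)[C@H]2CC1 | target

**Step count and risks**

Total steps: 29. Longest linear sequence: 19 (steps 1–15, then 26–29); the dioxane branch (steps 16–25) joins at step 26.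

Step 10 (key cycloaddition). What may go wrong is that ring closure is too slow at a temperature where the (Z)-diene undergoes [1,5]-hydrogen shift to the conjugated, unreactive 4-methylpenta-1,3-dienyl isomer, so that material is drained before it cyclises. The fallback changes the activating group to a formyl group that can be Lewis-acid activated at low temperature, with the same (Z)-diene and the same two bonds formed. Setting out from hydroxy aldehyde 14, a Wittig reaction with (triphenylphosphoranylidene)acetaldehyde (PhMe, 80 °C) would give (2E,6R,8Z)-5-hydroxy-4,4,6,10-tetramethylundeca-2,8,10-trienal F1. Dess–Martin oxidation would give the keto enal (2E,6R,8Z)-4,4,6,10-tetramethyl-5-oxoundeca-2,8,10-trienal F2. Me2AlCl (CH2Cl2, −78 → −20 °C) should then promote the tether-exo, formyl-endo cycloaddition to (1R,4aR,6R,8aR)-3,6,8,8-tetramethyl-7-oxo-1,2,4a,5,6,7,8,8a-octahydronaphthalene-1-carbaldehyde F3. Tsuji–Wilkinson decarbonylation (RhCl(PPh3)3, PhCN, 130 °C) removes the formyl group and comes back to the route at ketone 20.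

Step 23 (perhydrolysis). What may go wrong is loss of regiocontrol or partial ionisation at the tertiary carbon during the intermolecular acid-catalysed opening, which would erode the configuration at the quaternary peroxide carbon, or acid-induced rearrangement of the epoxy alcohol. The fallback reverses the order of the two C–O bond formations so that the tertiary C–O bond is made intramolecularly. Setting out from epoxy mesylate 36, SN2 displacement of the mesylate by hydrogen peroxide (50% H2O2, KOH, MeOH, 0 °C; inversion) would give tert-butyl{[(2S,3R)-3-hydroperoxy-5-[(2R,3R)-3-(hydroxymethyl)-2-methyloxiran-2-yl]-2-methylpentyl]oxy}diphenylsilane F4. Acid-catalysed 6-exo opening of its epoxide at the tertiary carbon (CSA, CH2Cl2, 0 °C; inversion) closes the dioxane and comes back to the route at diol 38.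

Step 26 (fragment union). What may go wrong is slow addition between two hindered partners, during which the basic ylide degrades the α-peroxy aldehyde, or fragmentation of the O–O bond from any alkoxide-type adduct. The fallback changes the olefination manifold to a Julia–Kocienski reaction run in Barbier mode, so that the carbanion is never present in excess. Setting out from alcohol 24, a Mitsunobu reaction with 1-phenyl-1H-tetrazole-5-thiol (PPh3, DIAD, THF) would give 1-phenyl-5-({[(4aR,8aS)-1,1,3,6-tetramethyl-1,4,4a,7,8,8a-hexahydronaphthalen-2-yl]methyl}sulfanyl)-1H-tetrazole F5. Molybdate/H2O2 oxidation would give 1-phenyl-5-({[(4aR,8aS)-1,1,3,6-tetramethyl-1,4,4a,7,8,8a-hexahydronaphthalen-2-yl]methyl}sulfonyl)-1H-tetrazole F6. Addition of KHMDS to a mixture of F6 and aldehyde 39 (DME, −60 °C) comes back to the route at diene 41.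

**Further compounds**

F1 | step 10 | (2E,6R,8Z)-5-hydroxy-4,4,6,10-tetramethylundeca-2,8,10-trienal | C=C(C)/C=C\C[C@@H](C)C(O)C(C)(C)/C=C/C=O
F2 | step 10 | (2E,6R,8Z)-4,4,6,10-tetramethyl-5-oxoundeca-2,8,10-trienal | C=C(C)/C=C\C[C@@H](C)C(=O)C(C)(C)/C=C/C=O
F3 | step 10 | (1R,4aR,6R,8aR)-3,6,8,8-tetramethyl-7-oxo-1,2,4a,5,6,7,8,8a-octahydronaphthalene-1-carbaldehyde | CC1=C[C@H]2C[C@@H](C)C(=O)C(C)(C)[C@H]2[C@H](C=O)C1
F4 | step 23 | tert-butyl{[(2S,3R)-3-hydroperoxy-5-[(2R,3R)-3-(hydroxymethyl)-2-methyloxiran-2-yl]-2-methylpentyl]oxy}diphenylsilane | OC[C@H]1O[C@]1(C)CC[C@@H](OO)[C@@H](C)CO[Si](c2ccccc2)(c2ccccc2)C(C)(C)C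
F5 | step 26 | 1-phenyl-5-({[(4aR,8aS)-1,1,3,6-tetramethyl-1,4,4a,7,8,8a-hexahydronaphthalen-2-yl]methyl}sulfanyl)-1H-tetrazole | CC1=C[C@H]2CC(C)=C(CSc3nnnn3-c3ccccc3)C(C)(C)[C@H]2CC1
F6 | step 26 | 1-phenyl-5-({[(4aR,8aS)-1,1,3,6-tetramethyl-1,4,4a,7,8,8a-hexahydronaphthalen-2-yl]methyl}sulfonyl)-1H-tetrazole | CC1=C[C@H]2CC(C)=C(CS(=O)(=O)c3nnnn3-c3ccccc3)C(C)(C)[C@H]2CC1
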